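## Analysis of the target

Target 29 is a linear, achiral chain of eleven benzene rings (A to K) joined by ten diaryl ether oxygens and carrying 28 free hydroxyl groups. It has no stereocentre, so nothing has to be set or related, and the diaryl ether axes are taken to rotate freely. Ring A is a 2,4,6-trihydroxyphenyl end group. Rings B, D, F, H and J are 2,6-dihydroxy-1,4-phenylenedioxy units. Rings C, E, G and I are pentaoxygenated benzenes with one hydrogen, and ring K is a 3,4,5-trihydroxyphenyl end group. Numbered as in ring C, each pentaoxygenated ring has at C1 the oxygen that belongs to the doubly ortho-oxygenated position C4 of ring B, at C2 the only C–H, at C3 to C5 three hydroxyls, and at C6 the oxygen bound to the unhindered C1 of ring D. The pyrogallol-type arrays in rings C, E, G, I and K are oxidised by air, above all as phenoxides, so the free hydroxyls can appear only in the last step and are carried as methyl ethers until then. The difficulty is twofold: five of the ten ether bonds end at a carbon flanked by two oxygen substituents (C2 of ring A, C4 of rings B, D, F, H, J), where cross-coupling at carbon is poor, and four rings carry five contiguous oxygenated carbons with three different roles. The strategy rests on ring C: C3 to C6 with their oxygens correspond to a squaric ester, C1 and C2 to an enol ether unit on the ring B oxygen, so the ring can be grown on that hindered oxygen instead of being coupled to it. The pair B–C recurs as D–E, F–G and H–I, so one building block serves four times.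

## Retrosynthetic reasoning

**29 to 28.** The 28 O–H bonds are traced back to methyl ethers in 28. Methyl ethers are what the purchasable aromatic building blocks already carry, and they survive organolithium reagents, heat and palladium catalysis. The forward step has to cleave 28 methyl ethers without touching the ten diaryl ether bonds.

**28 to 25 + 27, and 24, 22, 20, 18 to 23, 21, 19, 17 + 16.** The five ether bonds cut are those between an oxygen and the unhindered C1 of rings J, H, F, D and B. In the forward sense each is the same reaction, a hindered phenol coupled with an aryl chloride that has two free ortho positions. The phenols are 25, 23, 21, 19 and 17, the chlorides are 27 and, four times, 16. The other kind of ether bond, from oxygen to a doubly ortho-oxygenated carbon, is never made by coupling. Between couplings the silyl ether at C6 of the last ring is removed (24 to 25, 22 to 23, 20 to 21, 18 to 19). The gain is that the whole B–I section comes from a single compound, 16, and that ring A enters as the cheap phenol 17.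

**Why chlorine on 16.** The para substituent of ring B in 12, 15 and 16 is chlorine. A protected oxygen there (for instance a benzyl ether) would serve the key step equally. It would, however, be the correct atom only for ring B, and it would force the A–O–B bond to be made from a di-ortho-methoxy electrophile. In rings D, F and H the linking oxygen already comes from C6 of the preceding ring. Chlorine is inert to the lithium chemistry at –78 °C and to the thermolysis, and it is the coupling handle afterwards.

**27 to 2 + 26.** The J–O–K bond is cut at the unhindered C1 of ring K. Phenol 2 brings the hindered oxygen, 26 the ring K carbon. Copper catalysis activates the bromide of 26 and leaves the chloride of 2 for the later coupling.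

**16 to 15 to 12 (key disconnection).** After removal of the C3 methyl group, ring C of 15 is opened in the reverse of a 6π electrocyclisation at the C2–C3 bond and then closed to the cyclobutenone 12 in the reverse of a 4π ring opening. This is the place to cut because it turns the pentaoxygenated benzene into a squarate adduct in which all five oxygens are already attached and differentiated. The forward reaction has to open the four-membered ring with the vinyl group turning inward and form the C2–C3 bond.

**12 to 8 + 9.** The bond between the quaternary carbon of 12 (future C6) and the oxygen-bearing vinyl carbon (future C1) is cut. This gives the squarate 9 and a 1-aryloxyvinyl anion, generated from the vinyl bromide 8 by halogen–lithium exchange. A bromide is used, not a deprotonation of the parent vinyl ether, because the ring hydrogens between chlorine and methoxy would compete for the base.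

**8 to 7 to 4 to 2 + 3.** The bromine of 8 is placed alpha to oxygen by Markovnikov addition of hydrogen halide to the ynol ether 7. Compound 7 comes from the dichlorovinyl ether 4, the adduct of phenol 2 and 3. The shorter-looking sequence of vinyl ether, bromination and dehydrobromination was discarded: the alpha bromide of the dibromide ionises and the elimination gives the 2-bromovinyl ether, with the halogen on the wrong carbon. In the ynol ether route protonation at the terminal carbon fixes the regiochemistry. The two carbons of 3 become C1 and C2 of ring C, and the O–C1 bond to the hindered oxygen of ring B is made here by addition, not by coupling.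

**2 to 1.** The central methyl ether of 1 is removed. The central methoxy group of a 1,2,3-trimethoxyarene is the one a Lewis acid cleaves first, which gives the para-chlorinated hindered phenol with no regiochemical question.

## Alternatives that were turned down

**Alternative 1:** The C4 oxygen of rings C, E, G, I and K is disconnected to a formyl group. In the forward key step the pentaaldehyde A2 is treated with a peracid; each aryl group, flanked by two methoxy groups, migrates to oxygen (Baeyer–Villiger oxidation of the Dakin type), and methanolysis of the five formates gives A1.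
- For it: all rings would come from purchasable aromatics with no ring construction, five oxygens arrive in one operation, and a formyl group para to C1 could activate the hindered B–O–C bond for SNAr. On oxygen introduction per step it is as strong as or stronger than the chosen route.
- Against it: a peracid must act five times, completely, on a very electron-rich polyaryl ether, and each incomplete or over-oxidised site gives a by-product of nearly the same size and polarity. The formyl group is meta to C6, so the C6–O–D bonds gain nothing. The pentasubstituted benzaldehyde units are themselves multi-step compounds.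
- In its place the chosen strategy fixes the oxygen pattern by connectivity on a small unit, where failure is cheap, and uses no oxidant near the chain.

**Alternative 2:** Ring B is disconnected between rings A and C by a Danheiser benzannulation. Heating the ynol ether A4 with the cyclobutenone A5 gives, through a vinylketene, 2+2 cycloaddition, ring opening and 6π closure, the A–B–C unit A3.
- For it: three rings are united in one step, and both hindered ether bonds of ring B are carried in by the partners, not coupled. In convergence per step it is stronger than the chosen key step.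
- Against it: the ring it builds is the tetraoxygenated ring B, which is purchasable as a phenol of the type of 2, while the pentaoxygenated ring C has to be supplied ready-made as a brominated trimethoxyphenyl unit. The bromine of A3 sits at C6 of ring C between two substituents, so each C6–O–D bond would need a coupling at a doubly ortho-substituted carbon, four times, on a growing chain. Each further B-type ring would need a new ynol ether and a new cyclobutenone made from ever larger fragments.
- The chosen strategy puts the ring construction on the ring that cannot be bought and leaves only couplings at unhindered carbons.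

**Alternative 3:** Ring A is disconnected at C1–C2 to an open-chain triketide on the ring B oxygen. An alkoxide base closes the dioxo ester A7 by attack of the aryloxy-bearing carbanion on the ester, and the triketone aromatises to the A–B unit A6.
- For it: it is metal-free and mild, and it makes the A–O–B bond at the most hindered carbon of ring A without a coupling, a point on which it is stronger.
- Against it: ring A is the one ring that costs nothing here, since 17 is bought and joined in one step. The 3,5-dioxo ester can close through oxygen to a pyranone, and the carbanion between the two ketones is more easily formed than the one next to the aryloxy group. A6 has three free hydroxyls that need protection. None of the four pentaoxygenated rings is addressed.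
- The chosen strategy spends its effort where the structural problem lies.

Key step: step 6

Assumption: compounds 1, 3, 9, 17 and 26 are taken as catalogue chemicals; 12 is racemic and its single stereocentre disappears in step 6.

## Route

Step 1
Reactants: 1 5-chloro-1,2,3-trimethoxybenzene
Product: 2 4-chloro-2,6-dimethoxyphenol
Conditions: AlCl3 (1.5 equiv), CH2Cl2, 0 °C to rt; H2O
Reagents that add atoms: none
Why: Lewis-acid demethylation of an aryl methyl ether; the central methoxy group of a 1,2,3-trimethoxyarene is twisted out of the ring plane, is the most basic oxygen and chelates AlCl3 through a neighbouring methoxy group, so chloride removes that methyl group and the two outer ethers stay.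

Step 2
Reactants: 2 4-chloro-2,6-dimethoxyphenol; 3 trichloroethylene
Product: 4 5-chloro-2-{[(E)-1,2-dichloroethenyl]oxy}-1,3-dimethoxybenzene
Conditions: K2CO3, DMF, 70 °C
Reagents that add atoms: none
Why: Base converts trichloroethylene into dichloroacetylene by loss of HCl, the hindered phenoxide adds to this small linear electrophile and trans protonation gives the E-configured 1,2-dichlorovinyl ether, the standard entry to aryl ynol ethers; this step forms the bond from the ring B oxygen to the future C1 of ring C.

Step 3
Reactants: 4 5-chloro-2-{[(E)-1,2-dichloroethenyl]oxy}-1,3-dimethoxybenzene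
Product: 7 5-chloro-2-(ethynyloxy)-1,3-dimethoxybenzene, via 5-chloro-2-[(chloroethynyl)oxy]-1,3-dimethoxybenzene 5 (not isolated), via lithium (4-chloro-2,6-dimethoxyphenoxy)acetylide 6 (not isolated)
Conditions: n-BuLi (2.1 equiv), THF, –78 to –50 °C; H2O, –78 °C
Reagents that add atoms: none
Why: n-BuLi removes the vinylic hydrogen, loss of LiCl gives the chloroalkyne 5, chlorine–lithium exchange with the second equivalent gives the acetylide 6, and water protonates it to the terminal ynol ether; at –78 °C the aryl chloride and the ring hydrogens next to it should be left alone.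

Step 4
Reactants: 7 5-chloro-2-(ethynyloxy)-1,3-dimethoxybenzene
Product: 8 2-[(1-bromoethenyl)oxy]-5-chloro-1,3-dimethoxybenzene
Conditions: TMSBr (1.0 equiv), MeOH (1.0 equiv), CH2Cl2, –78 to –40 °C; used crude after filtration through basic alumina
Reagents that add atoms: bromotrimethylsilane, C[Si](C)(C)Br (gives HBr with MeOH)
Why: Markovnikov hydrohalogenation of an ynol ether: protonation at the terminal carbon gives the oxygen-stabilised ketene-oxonium cation and bromide adds at the oxygen-bearing carbon, so the bromine ends up alpha to oxygen; one equivalent of HBr at low temperature limits a second addition.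

Step 5
Reactants: 8 2-[(1-bromoethenyl)oxy]-5-chloro-1,3-dimethoxybenzene; 9 dimethyl squarate (3,4-dimethoxycyclobut-3-ene-1,2-dione)
Product: 12 4-(tert-butyldimethylsilyloxy)-4-[1-(4-chloro-2,6-dimethoxyphenoxy)ethenyl]-2,3-dimethoxycyclobut-2-en-1-one (racemic), via [1-(4-chloro-2,6-dimethoxyphenoxy)ethenyl]lithium 10 (not isolated), via lithium cyclobutenolate adduct 11 (not isolated)
Conditions: t-BuLi (2.0 equiv), THF, –78 °C, 10 min; cannula into 9 (1.2 equiv), THF, –78 °C; TBSOTf (1.3 equiv), –78 to 0 °C
Reagents that add atoms: tert-butyldimethylsilyl trifluoromethanesulfonate, CC(C)(C)[Si](C)(C)OS(=O)(=O)C(F)(F)F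
Why: Bromine–lithium exchange of the vinyl bromide is faster at –78 °C than metalation of the ring, the 1-aryloxyvinyllithium adds 1,2 to one carbonyl of the symmetrical squarate (the product is a vinylogous ester and does not add again), and the tertiary lithium alkoxide is silylated in the same flask; the new quaternary carbon forms as a racemate and is destroyed in step 6.

Step 6
Reactants: 12 4-(tert-butyldimethylsilyloxy)-4-[1-(4-chloro-2,6-dimethoxyphenoxy)ethenyl]-2,3-dimethoxycyclobut-2-en-1-one
Product: 15 4-(tert-butyldimethylsilyloxy)-5-(4-chloro-2,6-dimethoxyphenoxy)-2,3-dimethoxyphenol (B–C unit), via (Z)-dienylketene 13 (not isolated), via cyclohexa-2,4-dienone tautomer 14 (not isolated)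
Conditions: degassed toluene, 110 °C, Ar (p-xylene, 138 °C if slow)
Reagents that add atoms: none
Why: On heating, the cyclobutenone undergoes conrotatory 4π electrocyclic opening of the bond between the carbonyl carbon and the quaternary carbon and gives dienylketene 13. The opening is torquoselective: the silyloxy donor turns outward and the 1-aryloxyvinyl group inward, so the ketene and the vinyl CH2 lie on the same side of the central double bond. A thermally allowed disrotatory 6π electrocyclisation then joins the ketene carbon (future C3) to the CH2 carbon (future C2) and closes the six-membered ring as dienone 14, which enolises to phenol 15. The closest known reaction type is the Moore rearrangement of 4-alkenyl-4-oxycyclobutenones made from squarate esters, which gives highly oxygenated phenols and hydroquinone monoethers. No stereocentre is formed; the racemic quaternary carbon of 12 becomes the sp2 carbon C6. The step needs only the right sense of rotation in the ring opening, which the oxygen substituent on the quaternary carbon secures, and the substitution pattern of ring C follows from the connectivity of 12, so no regiochemical choice is left. The product holds the oxygen types of ring C apart: free hydroxyl at C3, silyl ether at C6 (para to the new hydroxyl, so the silyl group cannot migrate to it), methyl ethers at C4 and C5, and the C1 oxygen already bound to ring B. Aryl chloride, methyl ethers and silyl ether are inert at 110 °C, and degassed solvent protects the electron-rich phenol from air.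

Step 7
Reactants: 15 4-(tert-butyldimethylsilyloxy)-5-(4-chloro-2,6-dimethoxyphenoxy)-2,3-dimethoxyphenol
Product: 16 tert-butyl[6-(4-chloro-2,6-dimethoxyphenoxy)-2,3,4-trimethoxyphenoxy]dimethylsilane (building block for rings B–C, D–E, F–G, H–I)
Conditions: MeI, K2CO3, acetone, 40 °C
Reagents that add atoms: iodomethane, CI
Why: Williamson methylation of the only free phenol; the silyl ether, shielded between an aryloxy and a methoxy group, should not be touched by K2CO3 in acetone.

Step 8
Reactants: 16 tert-butyl[6-(4-chloro-2,6-dimethoxyphenoxy)-2,3,4-trimethoxyphenoxy]dimethylsilane; 17 2,4,6-trimethoxyphenol (1.5 equiv)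
Product: 18 A–B–C trimer silyl ether, tert-butyl{6-[2,6-dimethoxy-4-(2,4,6-trimethoxyphenoxy)phenoxy]-2,3,4-trimethoxyphenoxy}dimethylsilane
Conditions: Pd(OAc)2 (5 mol %), 2-(di-tert-butylphosphino)-2',4',6'-triisopropylbiphenyl (tBuXPhos, 10 mol %), K3PO4, toluene, 100 °C
Reagents that add atoms: none
Why: Pd-catalysed C–O cross-coupling of an aryl chloride with a phenol (Buchwald–Hartwig-type etherification): the C–Cl bond of 16 has two free ortho positions, so oxidative addition is easy, and the bulky phosphine together with the hindered, electron-rich phenoxide drives the C–O reductive elimination. The phenol has no free ortho or para position, so C-arylation cannot compete, and anhydrous K3PO4 in toluene should leave the silyl ether in place.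

Step 9
Reactants: 18 A–B–C trimer silyl ether
Product: 19 A–B–C trimer phenol, 6-[2,6-dimethoxy-4-(2,4,6-trimethoxyphenoxy)phenoxy]-2,3,4-trimethoxyphenol
Conditions: TBAF (1.2 equiv), AcOH (1.2 equiv), THF, 0 °C to rt
Reagents that add atoms: none
Why: Fluoride cleaves the aryl silyl ether; acetic acid protonates the electron-rich phenoxide at once and so protects it from air oxidation.

Step 10
Reactants: 19 A–B–C trimer phenol; 16 tert-butyl[6-(4-chloro-2,6-dimethoxyphenoxy)-2,3,4-trimethoxyphenoxy]dimethylsilane (1.5 equiv)
Product: 20 A–E pentamer silyl ether (19 arylated at its C6 oxygen by the chlorine-bearing carbon of 16; silyl ether on C6 of ring E)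
Conditions: Pd(OAc)2 (5 mol %), tBuXPhos (10 mol %), K3PO4, toluene, 100 °C
Reagents that add atoms: none
Why: Same C–O cross-coupling as in step 8, now with the C6 hydroxyl of ring C as the nucleophile; this phenol is blocked at both ortho positions and at the para position, so only O-arylation is possible, and the excess of the small chloride drives the larger partner to full conversion.

Step 11
Reactants: 20 A–E pentamer silyl ether
Product: 21 A–E pentamer phenol (free C6 hydroxyl on ring E)
Conditions: TBAF (1.2 equiv), AcOH (1.2 equiv), THF, 0 °C to rt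
Reagents that add atoms: none
Why: Fluoride-induced cleavage of the aryl silyl ether as in step 9, buffered with acetic acid.

Step 12
Reactants: 21 A–E pentamer phenol; 16 tert-butyl[6-(4-chloro-2,6-dimethoxyphenoxy)-2,3,4-trimethoxyphenoxy]dimethylsilane (1.5 equiv)
Product: 22 A–G heptamer silyl ether (silyl ether on C6 of ring G)
Conditions: Pd(OAc)2 (5 mol %), tBuXPhos (10 mol %), K3PO4, toluene, 100 °C
Reagents that add atoms: none
Why: Same Pd-catalysed etherification as in step 10; the reacting ends are identical, so chain length should not change the reactivity pattern.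

Step 13
Reactants: 22 A–G heptamer silyl ether
Product: 23 A–G heptamer phenol (free C6 hydroxyl on ring G)
Conditions: TBAF (1.2 equiv), AcOH (1.2 equiv), THF, 0 °C to rt
Reagents that add atoms: none
Why: Fluoride-induced cleavage of the aryl silyl ether as in step 9.

Step 14
Reactants: 23 A–G heptamer phenol; 16 tert-butyl[6-(4-chloro-2,6-dimethoxyphenoxy)-2,3,4-trimethoxyphenoxy]dimethylsilane (1.5 equiv)
Product: 24 A–I nonamer silyl ether (silyl ether on C6 of ring I)
Conditions: Pd(OAc)2 (5 mol %), tBuXPhos (10 mol %), K3PO4, toluene, 100 °C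
Reagents that add atoms: none
Why: Same Pd-catalysed etherification as in step 10.

Step 15
Reactants: 24 A–I nonamer silyl ether
Product: 25 A–I nonamer phenol (free C6 hydroxyl on ring I)
Conditions: TBAF (1.2 equiv), AcOH (1.2 equiv), THF, 0 °C to rt
Reagents that add atoms: none
Why: Fluoride-induced cleavage of the aryl silyl ether as in step 9.

Step 16
Reactants: 2 4-chloro-2,6-dimethoxyphenol; 26 5-bromo-1,2,3-trimethoxybenzene
Product: 27 5-chloro-1,3-dimethoxy-2-(3,4,5-trimethoxyphenoxy)benzene (J–K unit)
Conditions: CuI (10 mol %), picolinic acid (20 mol %), K3PO4, DMSO, 90 °C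
Reagents that add atoms: none
Why: Ullmann-type O-arylation of a di-ortho-substituted phenol with CuI and picolinic acid, a system suited to hindered phenols; copper activates only the aryl bromide, so the chlorine of 2 and of the product is kept for step 17.

Step 17
Reactants: 25 A–I nonamer phenol; 27 5-chloro-1,3-dimethoxy-2-(3,4,5-trimethoxyphenoxy)benzene (1.5 equiv)
Product: 28 per-O-methyl undecamer (octacosamethyl ether of 29)
Conditions: Pd(OAc)2 (5 mol %), tBuXPhos (10 mol %), K3PO4, toluene, 100 °C
Reagents that add atoms: none
Why: Same Pd-catalysed etherification as in step 10; 27 has the same unhindered chloride environment as 16.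

Step 18
Reactants: 28 per-O-methyl undecamer
Product: 29 target CNP0245174.0 (undecamer with 28 free hydroxyls)
Conditions: BBr3 (ca. 60 equiv), CH2Cl2, –78 °C to rt; degassed H2O; Sephadex LH-20, degassed MeOH, Ar
Reagents that add atoms: none
Why: Lewis-acid cleavage of aryl methyl ethers: bromide attacks the methyl group of each ether–boron adduct, while the diaryl ether bonds stay because bromide cannot substitute at an sp2 carbon; the product is handled under argon since the five pyrogallol-type rings oxidise readily.

## Compound list

1 | 5-chloro-1,2,3-trimethoxybenzene | COc1cc(Cl)cc(OC)c1OC | starting material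
2 | 4-chloro-2,6-dimethoxyphenol | COc1cc(Cl)cc(OC)c1O | intermediate
3 | trichloroethylene | ClC=C(Cl)Cl | starting material
4 | 5-chloro-2-{[(E)-1,2-dichloroethenyl]oxy}-1,3-dimethoxybenzene | COc1cc(Cl)cc(OC)c1O/C(Cl)=C\Cl | intermediate
5 | 5-chloro-2-[(chloroethynyl)oxy]-1,3-dimethoxybenzene | COc1cc(Cl)cc(OC)c1OC#CCl | intermediate (not isolated)
6 | lithium (4-chloro-2,6-dimethoxyphenoxy)acetylide | COc1cc(Cl)cc(OC)c1OC#C[Li] | intermediate (not isolated)
7 | 5-chloro-2-(ethynyloxy)-1,3-dimethoxybenzene | COc1cc(Cl)cc(OC)c1OC#C | intermediate
8 | 2-[(1-bromoethenyl)oxy]-5-chloro-1,3-dimethoxybenzene | COc1cc(Cl)cc(OC)c1OC(Br)=C | intermediate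
9 | dimethyl squarate (3,4-dimethoxycyclobut-3-ene-1,2-dione) | COC1=C(OC)C(=O)C1=O | starting material
10 | [1-(4-chloro-2,6-dimethoxyphenoxy)ethenyl]lithium | COc1cc(Cl)cc(OC)c1OC([Li])=C | intermediate (not isolated)
11 | lithium 1-[1-(4-chloro-2,6-dimethoxyphenoxy)ethenyl]-2,3-dimethoxy-4-oxocyclobut-2-en-1-olate (racemic) | COC1=C(OC)C([O-])(C(=C)Oc2c(OC)cc(Cl)cc2OC)C1=O.[Li+] | intermediate (not isolated)
12 | 4-(tert-butyldimethylsilyloxy)-4-[1-(4-chloro-2,6-dimethoxyphenoxy)ethenyl]-2,3-dimethoxycyclobut-2-en-1-one (racemic) | COC1=C(OC)C(O[Si](C)(C)C(C)(C)C)(C(=C)Oc2c(OC)cc(Cl)cc2OC)C1=O | intermediate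
13 | (3Z)-4-(tert-butyldimethylsilyloxy)-5-(4-chloro-2,6-dimethoxyphenoxy)-2,3-dimethoxyhexa-1,3,5-trien-1-one | O=C=C(OC)/C(OC)=C(/O[Si](C)(C)C(C)(C)C)C(=C)Oc1c(OC)cc(Cl)cc1OC | intermediate (not isolated)
14 | 4-(tert-butyldimethylsilyloxy)-5-(4-chloro-2,6-dimethoxyphenoxy)-2,3-dimethoxycyclohexa-2,4-dien-1-one | O=C1CC(Oc2c(OC)cc(Cl)cc2OC)=C(O[Si](C)(C)C(C)(C)C)C(OC)=C1OC | intermediate (not isolated)
15 | 4-(tert-butyldimethylsilyloxy)-5-(4-chloro-2,6-dimethoxyphenoxy)-2,3-dimethoxyphenol | Oc1cc(Oc2c(OC)cc(Cl)cc2OC)c(O[Si](C)(C)C(C)(C)C)c(OC)c1OC | intermediate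
16 | tert-butyl[6-(4-chloro-2,6-dimethoxyphenoxy)-2,3,4-trimethoxyphenoxy]dimethylsilane | COc1cc(Oc2c(OC)cc(Cl)cc2OC)c(O[Si](C)(C)C(C)(C)C)c(OC)c1OC | intermediate
17 | 2,4,6-trimethoxyphenol | COc1cc(OC)c(O)c(OC)c1 | starting material
18 | A–B–C trimer silyl ether, tert-butyl{6-[2,6-dimethoxy-4-(2,4,6-trimethoxyphenoxy)phenoxy]-2,3,4-trimethoxyphenoxy}dimethylsilane | COc1cc(OC)c(Oc2cc(OC)c(Oc3cc(OC)c(OC)c(OC)c3O[Si](C)(C)C(C)(C)C)c(OC)c2)c(OC)c1 | intermediate
19 | A–B–C trimer phenol, 6-[2,6-dimethoxy-4-(2,4,6-trimethoxyphenoxy)phenoxy]-2,3,4-trimethoxyphenol | COc1cc(OC)c(Oc2cc(OC)c(Oc3cc(OC)c(OC)c(OC)c3O)c(OC)c2)c(OC)c1 | intermediate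
20 | A–E pentamer silyl ether (permethylated rings A to E, tert-butyldimethylsilyl ether on C6 of ring E) | COc1cc(OC)c(Oc2cc(OC)c(Oc3cc(OC)c(OC)c(OC)c3Oc3cc(OC)c(Oc4cc(OC)c(OC)c(OC)c4O[Si](C)(C)C(C)(C)C)c(OC)c3)c(OC)c2)c(OC)c1 | intermediate
21 | A–E pentamer phenol (free C6 hydroxyl on ring E) | COc1cc(OC)c(Oc2cc(OC)c(Oc3cc(OC)c(OC)c(OC)c3Oc3cc(OC)c(Oc4cc(OC)c(OC)c(OC)c4O)c(OC)c3)c(OC)c2)c(OC)c1 | intermediate
22 | A–G heptamer silyl ether (tert-butyldimethylsilyl ether on C6 of ring G) | COc1cc(OC)c(Oc2cc(OC)c(Oc3cc(OC)c(OC)c(OC)c3Oc3cc(OC)c(Oc4cc(OC)c(OC)c(OC)c4Oc4cc(OC)c(Oc5cc(OC)c(OC)c(OC)c5O[Si](C)(C)C(C)(C)C)c(OC)c4)c(OC)c3)c(OC)c2)c(OC)c1 | intermediate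
23 | A–G heptamer phenol (free C6 hydroxyl on ring G) | COc1cc(OC)c(Oc2cc(OC)c(Oc3cc(OC)c(OC)c(OC)c3Oc3cc(OC)c(Oc4cc(OC)c(OC)c(OC)c4Oc4cc(OC)c(Oc5cc(OC)c(OC)c(OC)c5O)c(OC)c4)c(OC)c3)c(OC)c2)c(OC)c1 | intermediate
24 | A–I nonamer silyl ether (tert-butyldimethylsilyl ether on C6 of ring I) | COc1cc(OC)c(Oc2cc(OC)c(Oc3cc(OC)c(OC)c(OC)c3Oc3cc(OC)c(Oc4cc(OC)c(OC)c(OC)c4Oc4cc(OC)c(Oc5cc(OC)c(OC)c(OC)c5Oc5cc(OC)c(Oc6cc(OC)c(OC)c(OC)c6O[Si](C)(C)C(C)(C)C)c(OC)c5)c(OC)c4)c(OC)c3)c(OC)c2)c(OC)c1 | intermediate
25 | A–I nonamer phenol (free C6 hydroxyl on ring I) | COc1cc(OC)c(Oc2cc(OC)c(Oc3cc(OC)c(OC)c(OC)c3Oc3cc(OC)c(Oc4cc(OC)c(OC)c(OC)c4Oc4cc(OC)c(Oc5cc(OC)c(OC)c(OC)c5Oc5cc(OC)c(Oc6cc(OC)c(OC)c(OC)c6O)c(OC)c5)c(OC)c4)c(OC)c3)c(OC)c2)c(OC)c1 | intermediate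
26 | 5-bromo-1,2,3-trimethoxybenzene | COc1cc(Br)cc(OC)c1OC | starting material
27 | 5-chloro-1,3-dimethoxy-2-(3,4,5-trimethoxyphenoxy)benzene | COc1cc(Oc2c(OC)cc(Cl)cc2OC)cc(OC)c1OC | intermediate
28 | per-O-methyl undecamer (octacosamethyl ether of 29) | COc1cc(OC)c(Oc2cc(OC)c(Oc3cc(OC)c(OC)c(OC)c3Oc3cc(OC)c(Oc4cc(OC)c(OC)c(OC)c4Oc4cc(OC)c(Oc5cc(OC)c(OC)c(OC)c5Oc5cc(OC)c(Oc6cc(OC)c(OC)c(OC)c6Oc6cc(OC)c(Oc7cc(OC)c(OC)c(OC)c7)c(OC)c6)c(OC)c5)c(OC)c4)c(OC)c3)c(OC)c2)c(OC)c1 | intermediate
29 | CNP0245174.0, undecameric polyphenol with rings A to K and 28 free hydroxyls | Oc1cc(O)c(Oc2cc(O)c(Oc3cc(O)c(O)c(O)c3Oc3cc(O)c(Oc4cc(O)c(O)c(O)c4Oc4cc(O)c(Oc5cc(O)c(O)c(O)c5Oc5cc(O)c(Oc6cc(O)c(O)c(O)c6Oc6cc(O)c(Oc7cc(O)c(O)c(O)c7)c(O)c6)c(O)c5)c(O)c4)c(O)c3)c(O)c2)c(O)c1 | target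

## Step count and risk

Total step count: 18. Longest linear sequence: 17 (steps 1 to 15, 17 and 18); step 16 is a one-step side branch from 2.

**Step 6 (key step).** The most likely failure is diversion of the electron-rich ketene before it cyclises: intermolecular trapping, or thermal loss of the silyl group followed by air oxidation of the resulting hydroquinone. The ring opening needs a temperature at which such a crowded ketene has other options. The fallback sets out from 4 and returns at 16; it also bypasses steps 4 and 5. The acetylide 6, generated as in step 3, is added directly to 9 (THF, –78 °C; aqueous NH4Cl) to give 4-[(4-chloro-2,6-dimethoxyphenoxy)ethynyl]-4-hydroxy-2,3-dimethoxycyclobut-2-en-1-one F1. Heating F1 in toluene should give, through the enynylketene and its diradical with hydrogen transfer from the hydroxyl, 2-(4-chloro-2,6-dimethoxyphenoxy)-5,6-dimethoxy-1,4-benzoquinone F2. Reduction with Na2S2O4 gives 2-(4-chloro-2,6-dimethoxyphenoxy)-5,6-dimethoxybenzene-1,4-diol F3. One equivalent of MeI with K2CO3 should methylate the less hindered hydroxyl, the one next to the ring C–H, to give 6-(4-chloro-2,6-dimethoxyphenoxy)-2,3,4-trimethoxyphenol F4. Silylation with TBSCl and imidazole in DMF gives 16.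

**Step 4.** The α-bromo enol ether is acid- and moisture-sensitive. A second addition of HBr, hydrolysis to the aryl acetate on work-up, or polymerisation of the ynol ether before it reacts would each erode the material. The fallback sets out from 7 and returns at 10, the intermediate of step 5. Hydrostannation of 7 with Bu3SnH and Pd(PPh3)4 (THF, 0 °C) places tin on the oxygen-bearing carbon and gives the stable tributyl[1-(4-chloro-2,6-dimethoxyphenoxy)ethenyl]stannane F5. Tin–lithium exchange with one equivalent of n-BuLi at –78 °C gives 10, which is carried through step 5 as written. This also replaces the two equivalents of t-BuLi and so lowers the chance of ring metalation next to chlorine.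

**Step 10 (the same holds for steps 8, 12, 14 and 17).** The C–O reductive elimination may be slow with a phenoxide flanked by an aryloxy and a methoxy group. Hydrodechlorination of the chloride and transfer of the silyl group to the phenoxide would then take over. The fallback sets out from 16, uses 19, and returns at 20. Miyaura borylation of 16 (Pd2(dba)3, XPhos, B2pin2, KOAc, dioxane, 100 °C) gives tert-butyl{6-[2,6-dimethoxy-4-(4,4,5,5-tetramethyl-1,3,2-dioxaborolan-2-yl)phenoxy]-2,3,4-trimethoxyphenoxy}dimethylsilane F6. Oxidative Chan–Lam coupling of F6 with 19 (Cu(OAc)2, pyridine, B(OH)3, 4 Å MS, MeCN, air, 70 °C) gives 20. The bond is then formed from divalent copper under oxidative conditions and no longer depends on reductive elimination from palladium.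

**Step 18.** With 28 ethers, incomplete cleavage at a few sites and oxidative degradation of the free polyphenol during isolation are the likely losses. The fallback sets out from 28 and returns at 29. After the BBr3 treatment the crude product is not purified but acetylated at once (Ac2O, pyridine, DMAP) to the octacosaacetate of 29 F7. F7 is stable to air and silica, so partly demethylated material can be removed by chromatography. Acid-catalysed methanolysis (HCl generated from AcCl in degassed MeOH, rt, Ar) then releases 29 without any phenoxide being formed.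

## Further compounds

F1 | step 6 | 4-[(4-chloro-2,6-dimethoxyphenoxy)ethynyl]-4-hydroxy-2,3-dimethoxycyclobut-2-en-1-one (racemic) | COC1=C(OC)C(O)(C#COc2c(OC)cc(Cl)cc2OC)C1=O
F2 | step 6 | 2-(4-chloro-2,6-dimethoxyphenoxy)-5,6-dimethoxy-1,4-benzoquinone | O=C1C(Oc2c(OC)cc(Cl)cc2OC)=CC(=O)C(OC)=C1OC
F3 | step 6 | 2-(4-chloro-2,6-dimethoxyphenoxy)-5,6-dimethoxybenzene-1,4-diol | Oc1cc(Oc2c(OC)cc(Cl)cc2OC)c(O)c(OC)c1OC
F4 | step 6 | 6-(4-chloro-2,6-dimethoxyphenoxy)-2,3,4-trimethoxyphenol | COc1cc(Oc2c(OC)cc(Cl)cc2OC)c(O)c(OC)c1OC
F5 | step 4 | tributyl[1-(4-chloro-2,6-dimethoxyphenoxy)ethenyl]stannane | CCCC[Sn](CCCC)(CCCC)C(=C)Oc1c(OC)cc(Cl)cc1OC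
F6 | step 10 | tert-butyl{6-[2,6-dimethoxy-4-(4,4,5,5-tetramethyl-1,3,2-dioxaborolan-2-yl)phenoxy]-2,3,4-trimethoxyphenoxy}dimethylsilane | COc1cc(Oc2c(OC)cc(B3OC(C)(C)C(C)(C)O3)cc2OC)c(O[Si](C)(C)C(C)(C)C)c(OC)c1OC
F7 | step 18 | octacosaacetate of 29 | CC(=O)Oc1cc(OC(C)=O)c(Oc2cc(OC(C)=O)c(Oc3cc(OC(C)=O)c(OC(C)=O)c(OC(C)=O)c3Oc3cc(OC(C)=O)c(Oc4cc(OC(C)=O)c(OC(C)=O)c(OC(C)=O)c4Oc4cc(OC(C)=O)c(Oc5cc(OC(C)=O)c(OC(C)=O)c(OC(C)=O)c5Oc5cc(OC(C)=O)c(Oc6cc(OC(C)=O)c(OC(C)=O)c(OC(C)=O)c6Oc6cc(OC(C)=O)c(Oc7cc(OC(C)=O)c(OC(C)=O)c(OC(C)=O)c7)c(OC(C)=O)c6)c(OC(C)=O)c5)c(OC(C)=O)c4)c(OC(C)=O)c3)c(OC(C)=O)c2)c(OC(C)=O)c1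
A1 | alternative 1 | methyl-protected undecamer with free C4 hydroxyls on rings C, E, G, I and K | COc1cc(OC)c(Oc2cc(OC)c(Oc3cc(OC)c(O)c(OC)c3Oc3cc(OC)c(Oc4cc(OC)c(O)c(OC)c4Oc4cc(OC)c(Oc5cc(OC)c(O)c(OC)c5Oc5cc(OC)c(Oc6cc(OC)c(O)c(OC)c6Oc6cc(OC)c(Oc7cc(OC)c(O)c(OC)c7)c(OC)c6)c(OC)c5)c(OC)c4)c(OC)c3)c(OC)c2)c(OC)c1
A2 | alternative 1 | methyl-protected undecamer with formyl groups at C4 of rings C, E, G, I and K | COc1cc(OC)c(Oc2cc(OC)c(Oc3cc(OC)c(C=O)c(OC)c3Oc3cc(OC)c(Oc4cc(OC)c(C=O)c(OC)c4Oc4cc(OC)c(Oc5cc(OC)c(C=O)c(OC)c5Oc5cc(OC)c(Oc6cc(OC)c(C=O)c(OC)c6Oc6cc(OC)c(Oc7cc(OC)c(C=O)c(OC)c7)c(OC)c6)c(OC)c5)c(OC)c4)c(OC)c3)c(OC)c2)c(OC)c1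
A3 | alternative 2 | 2-(2-bromo-3,4,5-trimethoxyphenoxy)-3-ethoxy-5-(2,4,6-trimethoxyphenoxy)phenol | CCOc1cc(Oc2c(OC)cc(OC)cc2OC)cc(O)c1Oc1cc(OC)c(OC)c(OC)c1Br
A4 | alternative 2 | 2-(ethynyloxy)-1,3,5-trimethoxybenzene | COc1cc(OC)c(OC#C)c(OC)c1
A5 | alternative 2 | 4-(2-bromo-3,4,5-trimethoxyphenoxy)-3-ethoxycyclobut-2-en-1-one | CCOC1=CC(=O)C1Oc1cc(OC)c(OC)c(OC)c1Br
A6 | alternative 3 | 2-[4-(benzyloxy)-3,5-dimethoxyphenoxy]benzene-1,3,5-triol | Oc1cc(O)c(Oc2cc(OC)c(OCc3ccccc3)c(OC)c2)c(O)c1
A7 | alternative 3 | methyl 6-[4-(benzyloxy)-3,5-dimethoxyphenoxy]-3,5-dioxohexanoate | COC(=O)CC(=O)CC(=O)COc1cc(OC)c(OCc2ccccc2)c(OC)c1
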